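**Retrosynthetic overview**
- The lactone C–O bond of ring D is cut first, as carboxylate addition to an enone. The adjacent β-hydroxy ketone of ring C is cut as an aldol. Both lead back to one ring A/ring B seco-acid.
- Ring B, a cyclohept-4-enone, comes from Claisen ring expansion of a 2-methylene-5-alkenyl oxolane. That oxolane is made by C–O bond formation, the addition of an alcohol to an alkyne.
- The alkynol comes from the ring A aldehyde, a propiolate and iodide (halo-aldol), followed by a Heck coupling with methyl vinyl ketone.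
- Ring A comes from a catalytic asymmetric Diels–Alder reaction. The siloxydiene is built from methyl acetoacetate and a silylpropynal; the dienophile is 4-methylpenta-2,4-dienal.
- Order of ring formation: A, temporary oxolane, B, D, C.

Assumption: β-keto esters are drawn as the enol tautomer used in the target SMILES, and all starting materials named are catalogue items.

**Step 1**
Reactants: 1 methyl acetoacetate; 2 3-(trimethylsilyl)prop-2-ynal
Product: 3 methyl (2Z)-2-acetyl-5-(trimethylsilyl)pent-2-en-4-ynoate
Conditions: piperidine (10 mol%), AcOH (10 mol%), 4 Å MS, CH2Cl2, 0 °C → rt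
Reagents that add atoms: none
Why: Knoevenagel condensation at the only doubly activated CH2 gives mainly the Z isomer (alkynyl cis to the ester, trans to the acetyl group), which is purified by chromatography; no stereocentre is formed.

**Step 2**
Reactants: 3 methyl (2Z)-2-acetyl-5-(trimethylsilyl)pent-2-en-4-ynoate
Product: 4 methyl (2Z)-2-{1-[(triisopropylsilyl)oxy]ethenyl}-5-(trimethylsilyl)pent-2-en-4-ynoate
Conditions: TIPSOTf, Et3N, CH2Cl2, 0 °C
Reagents that add atoms: triisopropylsilyl trifluoromethanesulfonate (TIPSOTf), CC(C)[Si](C(C)C)(C(C)C)OS(=O)(=O)C(F)(F)F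
Why: Soft enolisation (silyl triflate/amine) at the only enolisable position, the acetyl CH3, gives the 2-silyloxydiene and leaves the trisubstituted alkene geometry untouched.

**Step 3**
Reactants: 5 methacrolein; 6 (triphenylphosphoranylidene)acetaldehyde
Product: 7 (2E)-4-methylpenta-2,4-dienal
Conditions: toluene, 80 °C (ylide as limiting reagent)
Reagents that add atoms: none
Why: Wittig olefination with a stabilised formyl ylide is E-selective and stops at the mono-homologated dienal when the ylide is limiting.

**Step 4**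
Reactants: 4 siloxydiene; 7 (2E)-4-methylpenta-2,4-dienal
Product: 8 methyl (4R,5S,6S)-5-formyl-4-(prop-1-en-2-yl)-2-[(triisopropylsilyl)oxy]-6-[(trimethylsilyl)ethynyl]cyclohex-1-ene-1-carboxylate (alkynyl and formyl cis; formyl and isopropenyl trans)
Conditions: (S)-3,3-diphenyl-1-(2-methylphenyl)tetrahydropyrrolo[1,2-c][1,3,2]oxazaborole (20 mol%), HNTf2 (18 mol%), CH2Cl2, −78 → −40 °C
Reagents that add atoms: none
Why: In this catalytic asymmetric Diels–Alder reaction the silyloxy-activated CH2 terminus bonds to the enal β-carbon, the endo transition state places the outside alkynyl group cis to the formyl group, the E-dienophile keeps formyl and isopropenyl trans, and the boron-bound enal is shielded so that the diene adds to its Cα-Re face, which sets all three ring A stereocentres.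

**Step 5**
Reactants: 9 propiolic acid; 10 2-(trimethylsilyl)ethanol
Product: 11 2-(trimethylsilyl)ethyl propiolate
Conditions: p-TsOH·H2O (5 mol%), toluene, Dean–Stark, reflux
Reagents that add atoms: none
Why: Fischer esterification driven by water removal gives an ester that fluoride cleaves later in the presence of the methyl ester.

**Step 6**
Reactants: 8 ring A aldehyde; 11 2-(trimethylsilyl)ethyl propiolate
Product: 12 2-(trimethylsilyl)ethyl (2Z)-2-{(S)-hydroxy[ring A unit of 8, configuration unchanged]methyl}-3-iodoprop-2-enoate (iodine cis to the ester)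
Conditions: MgI2 (1.5 equiv), CH2Cl2, −20 → 0 °C; then H2O
Reagents that add atoms: magnesium iodide, [Mg+2].[I-].[I-]
Why: In this magnesium iodide-promoted halo-aldol (β-iodo Morita–Baylis–Hillman) reaction iodide adds to the propiolate, the allenolate attacks only the aldehyde to give the kinetic Z-iodide, and Felkin–Anh attack anti to the isopropenyl-bearing ring carbon gives the (S)-carbinol.

**Step 7**
Reactants: 12 vinyl iodide; 13 methyl vinyl ketone
Product: 14 2-(trimethylsilyl)ethyl (2Z,4E)-2-{(S)-hydroxy[ring A unit of 8]methyl}-6-oxohepta-2,4-dienoate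
Conditions: Pd(OAc)2 (5 mol%), n-Bu4NCl, NaHCO3, DMF, 35 °C
Reagents that add atoms: none
Why: The Heck reaction under Jeffery conditions couples the vinyl iodide with retention and gives the E-enone, while the O-silyl group stops the β-keto ester from adding to methyl vinyl ketone and the C-silyl group keeps the alkyne out of the palladium chemistry.

**Step 8**
Reactants: 14 silylalkyne
Product: 15 terminal alkyne corresponding to 14 (all else unchanged)
Conditions: AgNO3 (10 mol%), CH2Cl2/MeOH/H2O (7:4:1), rt
Reagents that add atoms: none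
Why: Silver-catalysed protodesilylation cleaves only the alkynyl C–Si bond and leaves the silyl enol ether, the 2-silylethyl ester, the dienone and the stereocentres untouched.

**Step 9**
Reactants: 15 alkynol
Product: 17 cis-fused ring A/ring B cyclohept-4-enone diester bearing an (S)-configured CH with an (E)-3-oxobut-1-enyl arm, via exocyclic enol ether 16 (not isolated)
Conditions: Ph3PAuNTf2 (2 mol%), 2,6-di-tert-butylpyridine (10 mol%), toluene, rt; then BHT, 150 °C (sealed tube)
Reagents that add atoms: none
Why: Monovalent gold activates the terminal alkyne for 5-exo-dig attack of the secondary alcohol (alkynol cycloisomerisation, C–O bond), and the cis-fused 2-methylene-5-alkenyl oxolane then undergoes Claisen ring expansion with the dienoate on its convex face, so the (S)-carbinol configuration is transferred suprafacially to the new CH stereocentre and the ring alkene ends conjugated with the ester.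

**Step 10**
Reactants: 17 protected seco-ester
Product: 20 target CNP0268969.1, via seco-acid 18 (not isolated), via acetonyl lactone 19 (not isolated)
Conditions: n-Bu4NF (4 equiv), AcOH (4 equiv), THF, 0 → 35 °C
Reagents that add atoms: none
Why: Proposed new method: a fluoride-triggered carboxylate-first domino in which loss of both silyl groups gives 18, whose ammonium carboxylate (AcOH supplies the protons) adds reversibly 5-exo-trig to the enone and forms the lactone C–O bond; only the epimer of 19 with the acetonyl arm cis to the ring B CH2 can be drained by the acetate-mediated 5-(enolexo) aldol of the ring B ketone onto the methyl ketone, so the C–O stereocentre is corrected dynamically, the new C–C bond is forced cis to the lactone, and the methyl group ends on the convex face with the tertiary OH hydrogen-bonded to the ketone; the closest known reaction types are intramolecular oxa-Michael lactonisation of carboxylic acids onto enones and base-mediated intramolecular aldol addition, which have not been coupled into one operation that builds two rings on a cycloheptenone.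

**Compound list**
1 | methyl acetoacetate | CC(=O)CC(=O)OC | starting material
2 | 3-(trimethylsilyl)prop-2-ynal | C[Si](C)(C)C#CC=O | starting material
3 | methyl (2Z)-2-acetyl-5-(trimethylsilyl)pent-2-en-4-ynoate | CC(=O)/C(=C/C#C[Si](C)(C)C)C(=O)OC | intermediate
4 | methyl (2Z)-2-{1-[(triisopropylsilyl)oxy]ethenyl}-5-(trimethylsilyl)pent-2-en-4-ynoate | C=C(O[Si](C(C)C)(C(C)C)C(C)C)/C(=C/C#C[Si](C)(C)C)C(=O)OC | intermediate
5 | methacrolein | C=C(C)C=O | starting material
6 | (triphenylphosphoranylidene)acetaldehyde | O=CC=P(c1ccccc1)(c1ccccc1)c1ccccc1 | starting material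
7 | (2E)-4-methylpenta-2,4-dienal | C=C(C)/C=C/C=O | intermediate
8 | ring A aldehyde, (4R,5S,6S) | C=C(C)[C@@H]1CC(O[Si](C(C)C)(C(C)C)C(C)C)=C(C(=O)OC)[C@@H](C#C[Si](C)(C)C)[C@H]1C=O | intermediate
9 | propiolic acid | C#CC(=O)O | starting material
10 | 2-(trimethylsilyl)ethanol | C[Si](C)(C)CCO | starting material
11 | 2-(trimethylsilyl)ethyl propiolate | C#CC(=O)OCC[Si](C)(C)C | intermediate
12 | (Z)-β-iodo (S)-carbinol acrylate | C=C(C)[C@@H]1CC(O[Si](C(C)C)(C(C)C)C(C)C)=C(C(=O)OC)[C@@H](C#C[Si](C)(C)C)[C@H]1[C@H](O)/C(=C/I)C(=O)OCC[Si](C)(C)C | intermediate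
13 | methyl vinyl ketone | C=CC(C)=O | starting material
14 | (2Z,4E)-6-oxodienoate, silylalkyne | C=C(C)[C@@H]1CC(O[Si](C(C)C)(C(C)C)C(C)C)=C(C(=O)OC)[C@@H](C#C[Si](C)(C)C)[C@H]1[C@H](O)/C(=C/C=C/C(C)=O)C(=O)OCC[Si](C)(C)C | intermediate
15 | (2Z,4E)-6-oxodienoate, terminal alkyne | C=C(C)[C@@H]1CC(O[Si](C(C)C)(C(C)C)C(C)C)=C(C(=O)OC)[C@@H](C#C)[C@H]1[C@H](O)/C(=C/C=C/C(C)=O)C(=O)OCC[Si](C)(C)C | intermediate
16 | cis-fused exocyclic enol ether (methylene oxolane) | C=C(C)[C@@H]1CC(O[Si](C(C)C)(C(C)C)C(C)C)=C(C(=O)OC)[C@H]2C(=C)O[C@H](/C(=C/C=C/C(C)=O)C(=O)OCC[Si](C)(C)C)[C@H]21 | intermediate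
17 | ring A/ring B cycloheptenone diester | C=C(C)[C@@H]1CC(O[Si](C(C)C)(C(C)C)C(C)C)=C(C(=O)OC)[C@H]2C(=O)C[C@@H](/C=C/C(C)=O)C(C(=O)OCC[Si](C)(C)C)=C[C@H]21 | intermediate
18 | seco-acid | C=C(C)[C@@H]1CC(O)=C(C(=O)OC)[C@H]2C(=O)C[C@@H](/C=C/C(C)=O)C(C(=O)O)=C[C@H]21 | intermediate
19 | acetonyl lactone (rings A, B, D) | C=C(C)[C@@H]1CC(O)=C(C(=O)OC)[C@H]2C(=O)C[C@@H]3C(=C[C@H]21)C(=O)O[C@@H]3CC(C)=O | intermediate
20 | target CNP0268969.1 | C=C(C)[C@@H]1CC(O)=C(C(=O)OC)[C@H]2C(=O)[C@@H]3[C@@H]4C(=C[C@H]21)C(=O)O[C@@H]4C[C@]3(C)O | target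

**Totals**
Total step count: 10. Longest linear sequence: 8 (steps 1, 2, 4, 6, 7, 8, 9, 10).

**Steps most likely to fail**

Step 4. The diene is push–pull, so the risks are low reactivity, competing Mukaiyama aldol addition, and an uncertain sense or level of induction. The mirror-image catalyst is available if the sense is reversed. The fallback hands stereocontrol to a covalent auxiliary.
- It sets out from 7. Pinnick oxidation (NaClO2, NaH2PO4, 2-methylbut-2-ene) gives (2E)-4-methylpenta-2,4-dienoic acid F1.
- Pivaloyl chloride/Et3N gives the mixed pivalic anhydride F2, and lithiated (R)-4-benzyl-1,3-oxazolidin-2-one gives the N-dienoyl imide F3.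
- The Et2AlCl chelate of the imide reacts with 4 (CH2Cl2, −78 °C, endo, diene anti to the benzyl group, which is the Cα-Re face) to give the imide cycloadduct F4.
- LiBH4/MeOH releases the auxiliary and gives the primary alcohol F5. Dess–Martin oxidation comes back to the route at 8.

Step 9. The exocyclic enol ether may isomerise into the ring, or the dienone may not survive 150 °C. The fallback takes the enone out of the thermal step and builds the side chain by different C–C chemistry.
- It sets out from 12. Stille coupling with tributyl(vinyl)stannane (Pd2(dba)3, AsPh3, NMP, rt) gives the (2Z)-2-substituted penta-2,4-dienoate F6.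
- AgNO3-catalysed protodesilylation gives the terminal alkyne F7.
- The gold cyclisation gives the vinyl-substituted enol ether F8. Its Claisen rearrangement now runs on a robust, less electron-poor diene and gives the vinyl cycloheptenone F9.
- Cross metathesis with 13 (second-generation Hoveyda–Grubbs catalyst, CH2Cl2, 40 °C) comes back to the route at 17.

Step 10 (the new step). Three side reactions threaten it: C-Michael addition of the β-keto ester carbon to the enone, an unfavourable oxa-Michael equilibrium, and dehydration of the aldol. The fallback installs the oxygen by known stepwise chemistry.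
- It sets out from 17. Copper-catalysed asymmetric conjugate borylation (CuCl, NaOt-Bu, the Josiphos-type ligand enantiomer that gives the R product, B2pin2, MeOH, THF) gives the (R)-β-pinacolboryl ketone F10.
- NaBO3·4H2O oxidises it with retention to the (R)-β-hydroxy ketone F11.
- n-Bu4NF/AcOH gives the hydroxy seco-acid F12. EDC·HCl with catalytic DMAP closes the lactone and comes back to the route at 19.
- An ordinary DBU-catalysed intramolecular aldol addition (10 mol%, CH2Cl2, 0 °C) then takes 19 to 20.

**Further compounds**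
F1 | step 4 | (2E)-4-methylpenta-2,4-dienoic acid | C=C(C)/C=C/C(=O)O
F2 | step 4 | mixed pivalic anhydride | C=C(C)/C=C/C(=O)OC(=O)C(C)(C)C
F3 | step 4 | N-dienoyl imide | C=C(C)/C=C/C(=O)N1[C@H](Cc2ccccc2)COC1=O
F4 | step 4 | imide cycloadduct | C=C(C)[C@@H]1CC(O[Si](C(C)C)(C(C)C)C(C)C)=C(C(=O)OC)[C@@H](C#C[Si](C)(C)C)[C@H]1C(=O)N2[C@H](Cc3ccccc3)COC2=O
F5 | step 4 | primary alcohol | C=C(C)[C@@H]1CC(O[Si](C(C)C)(C(C)C)C(C)C)=C(C(=O)OC)[C@@H](C#C[Si](C)(C)C)[C@H]1CO
F6 | step 9 | (2Z)-2-substituted penta-2,4-dienoate | C=C(C)[C@@H]1CC(O[Si](C(C)C)(C(C)C)C(C)C)=C(C(=O)OC)[C@@H](C#C[Si](C)(C)C)[C@H]1[C@H](O)/C(=C/C=C)C(=O)OCC[Si](C)(C)C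
F7 | step 9 | terminal alkyne | C=C(C)[C@@H]1CC(O[Si](C(C)C)(C(C)C)C(C)C)=C(C(=O)OC)[C@@H](C#C)[C@H]1[C@H](O)/C(=C/C=C)C(=O)OCC[Si](C)(C)C
F8 | step 9 | vinyl-substituted enol ether | C=C(C)[C@@H]1CC(O[Si](C(C)C)(C(C)C)C(C)C)=C(C(=O)OC)[C@H]2C(=C)O[C@H](/C(=C/C=C)C(=O)OCC[Si](C)(C)C)[C@H]21
F9 | step 9 | vinyl cycloheptenone | C=C(C)[C@@H]1CC(O[Si](C(C)C)(C(C)C)C(C)C)=C(C(=O)OC)[C@H]2C(=O)C[C@@H](C=C)C(C(=O)OCC[Si](C)(C)C)=C[C@H]21
F10 | step 10 | (R)-β-pinacolboryl ketone | C=C(C)[C@@H]1CC(O[Si](C(C)C)(C(C)C)C(C)C)=C(C(=O)OC)[C@H]2C(=O)C[C@@H]([C@H](B3OC(C)(C)C(C)(C)O3)CC(C)=O)C(C(=O)OCC[Si](C)(C)C)=C[C@H]21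
F11 | step 10 | (R)-β-hydroxy ketone | C=C(C)[C@@H]1CC(O[Si](C(C)C)(C(C)C)C(C)C)=C(C(=O)OC)[C@H]2C(=O)C[C@@H]([C@H](O)CC(C)=O)C(C(=O)OCC[Si](C)(C)C)=C[C@H]21
F12 | step 10 | hydroxy seco-acid | C=C(C)[C@@H]1CC(O)=C(C(=O)OC)[C@H]2C(=O)C[C@@H]([C@H](O)CC(C)=O)C(C(=O)O)=C[C@H]21
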